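The eight-membered carbocycle (C1 lactone-bearing bridgehead, C2 bridging ketone, C3 oxygenated bridgehead, C4 ketone, C5 acyl-bearing CH, C6 methyl-bearing quaternary carbon, C7 prenylated CH, C8 methylene) is divided into two four-carbon halves, C2–C1–C8–C7 and C3–C4–C5–C6. A vinylketene and a 2-siloxydiene are united in one thermal operation: ketene [2+2] cycloaddition forms C2–C3, and Cope rearrangement of the resulting cis-2,3-divinylcyclobutanone forms C6–C7 and delivers the cyclooctadienone with the C2 ketone and the masked C4 ketone in place. The γ-lactone bridge (C1–C9(=O)–O–C3) is closed afterwards by reductive acyl transfer from a C3 carbonate.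

Key step: step 11

Remark: C5 is a β-diketone methine that equilibrates through its enol; it is assumed that the configuration drawn for the target is the thermodynamic one (acyl group anti to the larger substituent on C6) and is reached after step 15. Locants C1–C9 are those defined above.

Step 1
Reactants: 1 neryl acetate
Product: 2 (2Z)-6,7-epoxy-3,7-dimethyloct-2-en-1-yl acetate
Conditions: mCPBA, NaHCO3, CH2Cl2, 0 °C
Reagents that add atoms: mCPBA (3-chloroperoxybenzoic acid), OOC(=O)c1cccc(Cl)c1
Why: Prilezhaev epoxidation should take the electron-rich 6,7-alkene in preference to the 2,3-alkene, which is deactivated by the allylic acetate; the epoxide stereocentre is racemic and is removed in step 2.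

Step 2
Reactants: 2 (2Z)-6,7-epoxy-3,7-dimethyloct-2-en-1-yl acetate
Product: 5 (2Z,5E)-7-hydroxy-3,7-dimethylocta-2,5-dien-1-yl acetate, via hydroxy selenide 3 (not isolated), via selenoxide 4 (not isolated)
Conditions: (PhSe)2, NaBH4, EtOH, then 2, reflux; H2O2 (30% aq.), THF, 0 °C → rt
Reagents that add atoms: none
Why: Selenolate opening of the epoxide at the less hindered secondary carbon, oxidation and selenoxide syn-elimination (possible only away from the hydrogen-free carbinol carbon) should give the (E)-allylic tertiary alcohol, the known epoxide-to-allylic-alcohol transposition.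

Step 3
Reactants: 5 (2Z,5E)-7-hydroxy-3,7-dimethylocta-2,5-dien-1-yl acetate
Product: 6 (2Z,5E)-3,7-dimethylocta-2,5-diene-1,7-diol
Conditions: K2CO3 (cat.), MeOH, rt
Reagents that add atoms: none
Why: Base-catalysed transesterification removes the acetate; any acetate already lost in step 2 converges on the same diol.

Step 4
Reactants: 6 (2Z,5E)-3,7-dimethylocta-2,5-diene-1,7-diol
Product: 7 (2Z,5E)-7-hydroxy-3,7-dimethylocta-2,5-dienal
Conditions: MnO2, CH2Cl2, rt
Reagents that add atoms: none
Why: Allylic oxidation with MnO2 touches only the primary allylic alcohol (the tertiary one cannot be oxidised) and its neutral conditions should preserve the (Z)-enal and the skipped diene.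

Step 5
Reactants: 7 (2Z,5E)-7-hydroxy-3,7-dimethylocta-2,5-dienal, 8 5-bromo-2-methylpent-2-ene
Product: 10 (7Z,10E)-2,8,12-trimethyltrideca-2,7,10-triene-6,12-diol, via 4-methylpent-3-enylmagnesium bromide 9 (not isolated)
Conditions: 8, Mg, THF; then 7 (0.45 equiv), −78 → 0 °C; NH4Cl aq.
Reagents that add atoms: none
Why: Grignard 1,2-addition to the enal (one equivalent of 9 is consumed by the tertiary hydroxyl) should give the allylic alcohol, whose new carbinol centre is racemic and is oxidised in step 6.

Step 6
Reactants: 10 (7Z,10E)-2,8,12-trimethyltrideca-2,7,10-triene-6,12-diol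
Product: 11 (7Z,10E)-12-hydroxy-2,8,12-trimethyltrideca-2,7,10-trien-6-one
Conditions: MnO2, CH2Cl2, rt
Reagents that add atoms: none
Why: Allylic oxidation of the secondary alcohol under neutral conditions should give the (Z)-enone without isomerising the trisubstituted double bond.

Step 7
Reactants: 11 (7Z,10E)-12-hydroxy-2,8,12-trimethyltrideca-2,7,10-trien-6-one
Product: 12 (5Z,7Z,10E)-6,12-bis(triethylsilyloxy)-2,8,12-trimethyltrideca-2,5,7,10-tetraene
Conditions: LiN(iPr)2 (2.3 equiv), THF–DMPU, −78 °C; Et3SiOTf (2.4 equiv), −78 → 0 °C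
Reagents that add atoms: triethylsilyl trifluoromethanesulfonate, CC[Si](CC)(CC)OS(=O)(=O)C(F)(F)F
Why: Kinetic α′-deprotonation of the enone (cross-conjugated enolate, Z geometry favoured in the presence of DMPU) and O-silylation of both the enolate and the tertiary alkoxide should give the 2-siloxydiene, with the prenyl-bearing carbon cis to the siloxy group.

Step 8
Reactants: 13 5-methylhex-4-enal, 14 malonic acid
Product: 15 (3E)-7-methylocta-3,6-dienoic acid
Conditions: piperidinium acetate (cat.), DMSO, 100 °C
Reagents that add atoms: none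
Why: Knoevenagel–Doebner condensation with decarboxylation under these β,γ-selective conditions should give the (E)-alk-3-enoic acid.

Step 9
Reactants: 15 (3E)-7-methylocta-3,6-dienoic acid, 16 prenyl bromide
Product: 17 (3E)-7-methyl-2-(3-methylbut-2-en-1-yl)octa-3,6-dienoic acid (racemic)
Conditions: LiN(iPr)2 (2.2 equiv), THF, −78 → 0 °C; 16, −78 °C; dilute HCl
Reagents that add atoms: none
Why: The dienediolate of a β,γ-unsaturated acid is alkylated at the α-carbon with retention of the (E)-alkene; the new α-centre is racemic and becomes sp2 in step 11.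

Step 10
Reactants: 17 (3E)-7-methyl-2-(3-methylbut-2-en-1-yl)octa-3,6-dienoic acid
Product: 18 (3E)-7-methyl-2-(3-methylbut-2-en-1-yl)octa-3,6-dienoyl chloride
Conditions: (COCl)2, DMF (cat.), CH2Cl2, 0 °C → rt
Reagents that add atoms: oxalyl chloride, O=C(Cl)C(Cl)=O
Why: Acid chloride formation through the chloroiminium (Vilsmeier-type) activation is neutral enough to leave the skipped diene untouched; 18 is used crude.

Step 11
Reactants: 18 (3E)-7-methyl-2-(3-methylbut-2-en-1-yl)octa-3,6-dienoyl chloride, 12 (5Z,7Z,10E)-6,12-bis(triethylsilyloxy)-2,8,12-trimethyltrideca-2,5,7,10-tetraene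
Product: 21 racemic cycloocta-dienone (C2 ketone; C1=C8 and C4=C5 double bonds; C4 triethylsilyl enol ether), via vinylketene 19 (not isolated), via cis-2,3-divinylcyclobutanone 20 (not isolated)
Conditions: Et3N, toluene, slow addition of 18 to 12 (1.2 equiv) at 25 °C, then 110 °C
Reagents that add atoms: none
Why: Triethylamine dehydrochlorinates 18 to the (E)-vinylketene 19, whose carbonyl carbon (C2) is attacked by the siloxy-activated terminus C3 of 12 in a ketene–alkene [2+2] cycloaddition that also joins C1 to C4 and gives the cis-2,3-divinylcyclobutanone 20. This push–pull cyclobutane (acyl on C1, siloxy on C4) then undergoes a [3,3] sigmatropic (Cope) rearrangement through a boat transition state, breaking C1–C4 and forming C6–C7. The closest known reaction type is the [4+4] annulation of vinylketenes with 1,3-dienes to cycloocta-2,6-dienones. The four-membered ring closes by [2+2] cycloaddition and is transient, and the eight-membered ring closes by the four-carbon ring expansion of the [3,3] shift. C6 and C7 are set relative to each other by the alkene geometries, because the outward substituents of the two vinyl termini (prenyl on C7 from the (3E) alkene of 18, methyl on C6 from the (7Z) alkene of 12) must end up cis; the C3 centre arises from the (5Z) enol ether, which puts hydrogen on the face of the vinyl groups so that the boat is not blocked, and is erased in step 12. The step needs regioselectivity (C2 to C3) and chemoselectivity over the isolated trisubstituted alkenes, both secured by the enol ether as the only alkene nucleophilic enough for a ketene and by the cation-stabilising siloxy and alkenyl groups on C4; the product is racemic and is resolved in step 12.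

Step 12
Reactants: 21 racemic cycloocta-dienone
Product: 23 C3 (−)-menthyl carbonate (single diastereomer), via potassium alkoxide 22 (not isolated)
Conditions: KN(SiMe3)2, THF, −78 °C; 2-(phenylsulfonyl)-3-phenyloxaziridine; (−)-menthyl chloroformate, −78 → 0 °C; separation of the two diastereomers on silica
Reagents that add atoms: 2-(phenylsulfonyl)-3-phenyloxaziridine, O=S(=O)(N1OC1c1ccccc1)c1ccccc1; (1R)-(−)-menthyl chloroformate, ClC(=O)O[C@@H]1C[C@H](C)CC[C@H]1C(C)C
Why: Enolate oxidation with an N-sulfonyloxaziridine followed by O-acylation; oxygen should enter planar C3 from the convex face of the tub-shaped ring, opposite the fold in which the C6 side chain points inward, so that O ends up on the face of the C7 prenyl and C6 methyl groups, and the menthyl group converts the racemate into two separable diastereomers (classical resolution).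

Step 13
Reactants: 23 C3 (−)-menthyl carbonate
Product: 25 bicyclic β-keto γ-lactone (C4 triethylsilyl enol ether), via lithium enolate 24 (not isolated)
Conditions: LiBH(s-Bu)3, THF, −78 → 0 °C; NH4Cl aq.
Reagents that add atoms: none
Why: Conjugate reduction of the hindered enone delivers hydride to C8, and the resulting C1 enolate is acylated intramolecularly by the carbonate (Dieckmann-type closure of the five-membered lactone with loss of menthoxide); the tether from C3–O allows only the cis bridge, so the C1 quaternary centre is set by C3, and C4 stays masked so no C5 enolate can attack the new lactone.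

Step 14
Reactants: 25 bicyclic β-keto γ-lactone, 26 isobutyraldehyde
Product: 27 C5 aldol adduct (mixture at C5 and at the carbinol carbon)
Conditions: 26, BF3·OEt2, CH2Cl2, −78 °C; NaHCO3 aq.
Reagents that add atoms: none
Why: Mukaiyama aldol addition of the C4 silyl enol ether forms the C5–acyl carbon bond regiospecifically without a free enolate; both new centres are removed or equilibrated in step 15.

Step 15
Reactants: 27 C5 aldol adduct
Product: 28 triethylsilyl ether of the tertiary alcohol corresponding to the target (β-diketone)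
Conditions: Dess–Martin periodinane, NaHCO3, CH2Cl2, rt
Reagents that add atoms: none
Why: Dess–Martin oxidation of the β-hydroxy ketone gives the β-diketone, and C5 should settle through the enol to the configuration with the isobutyryl group anti to the C6 side chain.

Step 16
Reactants: 28 triethylsilyl ether
Product: 29 target hydroperoxide
Conditions: H2O2 (anhydrous, Et2O), TsOH·H2O (cat.), −20 → 0 °C
Reagents that add atoms: hydrogen peroxide, OO
Why: Acid-catalysed perhydrolysis (SN1 substitution) of the tertiary allylic silyl ether: the allyl cation should be captured by H2O2 at its tertiary terminus under kinetic control, keeping the (E)-alkene, while the isolated prenyl groups are not protonated by catalytic sulfonic acid at low temperature.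

Compound list
1 | neryl acetate, (2Z)-3,7-dimethylocta-2,6-dien-1-yl acetate | CC(=O)OC/C=C(C)\CCC=C(C)C | starting material
2 | (2Z)-6,7-epoxy-3,7-dimethyloct-2-en-1-yl acetate, racemic epoxide | CC(=O)OC/C=C(C)\CCC1OC1(C)C | intermediate
3 | (2Z)-7-hydroxy-3,7-dimethyl-6-(phenylselanyl)oct-2-en-1-yl acetate | CC(=O)OC/C=C(C)\CCC([Se]c1ccccc1)C(C)(C)O | intermediate
4 | selenoxide of 3 | CC(=O)OC/C=C(C)\CCC([Se](=O)c1ccccc1)C(C)(C)O | intermediate
5 | (2Z,5E)-7-hydroxy-3,7-dimethylocta-2,5-dien-1-yl acetate | CC(=O)OC/C=C(C)\C/C=C/C(C)(C)O | intermediate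
6 | (2Z,5E)-3,7-dimethylocta-2,5-diene-1,7-diol | OC/C=C(C)\C/C=C/C(C)(C)O | intermediate
7 | (2Z,5E)-7-hydroxy-3,7-dimethylocta-2,5-dienal | O=C/C=C(C)\C/C=C/C(C)(C)O | intermediate
8 | 5-bromo-2-methylpent-2-ene | CC(C)=CCCBr | starting material
9 | 4-methylpent-3-enylmagnesium bromide | CC(C)=CCC[Mg]Br | intermediate
10 | (7Z,10E)-2,8,12-trimethyltrideca-2,7,10-triene-6,12-diol, racemic at C6 | CC(C)=CCCC(O)/C=C(C)\C/C=C/C(C)(C)O | intermediate
11 | (7Z,10E)-12-hydroxy-2,8,12-trimethyltrideca-2,7,10-trien-6-one | CC(C)=CCCC(=O)/C=C(C)\C/C=C/C(C)(C)O | intermediate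
12 | (5Z,7Z,10E)-6,12-bis(triethylsilyloxy)-2,8,12-trimethyltrideca-2,5,7,10-tetraene | CC(C)=CC/C=C(O[Si](CC)(CC)CC)/C=C(C)\C/C=C/C(C)(C)O[Si](CC)(CC)CC | intermediate
13 | 5-methylhex-4-enal | CC(C)=CCCC=O | starting material
14 | malonic acid | OC(=O)CC(O)=O | starting material
15 | (3E)-7-methylocta-3,6-dienoic acid | CC(C)=CC/C=C/CC(O)=O | intermediate
16 | prenyl bromide, 1-bromo-3-methylbut-2-ene | CC(C)=CCBr | starting material
17 | (3E)-7-methyl-2-(3-methylbut-2-en-1-yl)octa-3,6-dienoic acid, racemic | CC(C)=CC/C=C/C(CC=C(C)C)C(O)=O | intermediate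
18 | (3E)-7-methyl-2-(3-methylbut-2-en-1-yl)octa-3,6-dienoyl chloride, racemic | CC(C)=CC/C=C/C(CC=C(C)C)C(Cl)=O | intermediate
19 | vinylketene, (3E)-7-methyl-2-(3-methylbut-2-en-1-yl)octa-1,3,6-trien-1-one | CC(C)=CC/C=C/C(CC=C(C)C)=C=O | intermediate
20 | cis-2,3-divinylcyclobutanone: cyclobutanone carbonyl = C2; C3 bears H (on the face of the two alkenyl groups) and prenyl; C4 bears triethylsilyloxy and the (Z)-alkenyl chain; C1 bears prenyl and the (E)-alkenyl chain; the two alkenyl groups cis; racemic, enantiomer shown is the one carried on | O=C1[C@@H](CC=C(C)C)[C@](O[Si](CC)(CC)CC)(/C=C(C)\C/C=C/C(C)(C)O[Si](CC)(CC)CC)[C@]1(CC=C(C)C)/C=C/CC=C(C)C | intermediate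
21 | cycloocta-dienone: C2 ketone, C1=C8 and C4=C5 ring double bonds, prenyl on C1, C3 and C7, triethylsilyl enol ether at C4, C6 bearing methyl and the (E)-4-methyl-4-(triethylsilyloxy)pent-2-enyl chain; C7 prenyl cis to C6 methyl, C3 prenyl on the same face as these; racemic, enantiomer shown is the one carried on | CC(C)=CC[C@H]1/C=C(CC=C(C)C)\C(=O)[C@@H](CC=C(C)C)/C(O[Si](CC)(CC)CC)=C\[C@]1(C)C/C=C/C(C)(C)O[Si](CC)(CC)CC | intermediate
22 | potassium alkoxide of the C3 tertiary α-hydroxy ketone (oxygen on the face of the C7 prenyl and C6 methyl groups); racemic, enantiomer shown is the one carried on | CC(C)=CC[C@H]1/C=C(CC=C(C)C)\C(=O)[C@@](CC=C(C)C)([O-])/C(O[Si](CC)(CC)CC)=C\[C@]1(C)C/C=C/C(C)(C)O[Si](CC)(CC)CC.[K+] | intermediate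
23 | C3 (1R,2S,5R)-menthyl carbonate of 22, single diastereomer | CC(C)=CC[C@H]1/C=C(CC=C(C)C)\C(=O)[C@@](CC=C(C)C)(OC(=O)O[C@@H]2C[C@H](C)CC[C@H]2C(C)C)/C(O[Si](CC)(CC)CC)=C\[C@]1(C)C/C=C/C(C)(C)O[Si](CC)(CC)CC | intermediate
24 | lithium C1=C2 enolate formed by hydride addition to C8 of 23 | CC(C)=CC[C@H]1C/C(CC=C(C)C)=C([O-])\[C@@](CC=C(C)C)(OC(=O)O[C@@H]2C[C@H](C)CC[C@H]2C(C)C)/C(O[Si](CC)(CC)CC)=C\[C@]1(C)C/C=C/C(C)(C)O[Si](CC)(CC)CC.[Li+] | intermediate
25 | bicyclic β-keto γ-lactone: C1–C9(=O)–O–C3 bridge, C2 ketone, C4=C5 triethylsilyl enol ether, prenyl on C1, C3 and C7, C6 methyl and silyloxy side chain, configuration as in the target | CC(C)=CC[C@H]1C[C@@]2(CC=C(C)C)C(=O)O[C@@](CC=C(C)C)(/C(O[Si](CC)(CC)CC)=C\[C@]1(C)C/C=C/C(C)(C)O[Si](CC)(CC)CC)C2=O | intermediate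
26 | isobutyraldehyde | CC(C)C=O | starting material
27 | C5 aldol adduct: C4 ketone, C5 bearing 1-hydroxy-2-methylpropyl; mixture at C5 and the carbinol carbon | CC(C)=CC[C@H]1C[C@@]2(CC=C(C)C)C(=O)O[C@@](CC=C(C)C)(C(=O)C(C(O)C(C)C)[C@]1(C)C/C=C/C(C)(C)O[Si](CC)(CC)CC)C2=O | intermediate
28 | triethylsilyl ether of the tertiary alcohol corresponding to the target, C5 isobutyryl, configuration as in the target | CC(C)=CC[C@H]1C[C@@]2(CC=C(C)C)C(=O)O[C@@](CC=C(C)C)(C(=O)[C@@H](C(=O)C(C)C)[C@]1(C)C/C=C/C(C)(C)O[Si](CC)(CC)CC)C2=O | intermediate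
29 | target hydroperoxide | CC(C)=CC[C@H]1C[C@@]2(CC=C(C)C)C(=O)O[C@@](CC=C(C)C)(C(=O)[C@@H](C(=O)C(C)C)[C@]1(C)C/C=C/C(C)(C)OO)C2=O | target

Total step count: 16. Longest linear sequence: 13 steps (steps 1–7 and 11–16).

Steps most likely to fail

Step 11. The vinylketene may be lost by dimerisation or oligomerisation before the hindered trisubstituted enol ether intercepts it, so that neither ring bond forms. The fallback sets out from 18 and 12 and returns at 21. Acid chloride 18 would be converted with pyrrolidine and Et3N into the N-acylpyrrolidine F1. Activation of F1 with Tf2O and 2,4,6-collidine in CH2Cl2 at −78 °C should give a vinylketeniminium salt, which does not dimerise and is far more electrophilic than the ketene. Its [2+2] cycloaddition with 12 and the charge-accelerated [3,3] shift of the cyclobutaniminium ion should lead to the cyclooctadienyl iminium triflate F2, which aqueous NaHCO3 hydrolyses to 21.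

Step 12. The two diastereomeric menthyl carbonates may co-elute, so that no resolution is achieved. The fallback sets out from 21 and returns at 25. The enantiomers of 21 would be separated by preparative HPLC on a chiral stationary phase. The wanted enantiomer would then be deprotonated with KN(SiMe3)2 and treated with dibenzyl peroxydicarbonate, which transfers the oxygen and the carbonate in one electrophile and should give the benzyl carbonate F3. Under the conditions of step 13, F3 should give 25 with loss of benzyl alcohol.

Step 16. Ionisation under Brønsted acid may lead to capture of the allyl cation at its secondary terminus (allylic transposition) or to protonation of prenyl groups. The fallback sets out from 28 and returns at 29 by a radical path. HF·pyridine would give the tertiary alcohol F4, and Burgess reagent would dehydrate it to the 1,3-diene F5 (only methyl hydrogens are available for elimination). Hydroperoxysilylation with Co(thd)2, O2 and Et3SiH (Isayama–Mukaiyama reaction, limiting silane) relies on hydrogen-atom transfer to the terminal methylene of the conjugated diene being faster than to the isolated trisubstituted alkenes. Capture of the allyl radical by O2 at the tertiary terminus should give the triethylsilyl peroxide F6, and brief treatment with HF·pyridine would release 29.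

Further compounds
F1 | step 11 | 1-[(3E)-7-methyl-2-(3-methylbut-2-en-1-yl)octa-3,6-dienoyl]pyrrolidine, racemic | CC(C)=CC/C=C/C(CC=C(C)C)C(=O)N1CCCC1
F2 | step 11 | cyclooctadienyl pyrrolidinium (iminium) triflate, the C2 iminium analogue of 21, racemic | CC(C)=CC[C@H]1/C=C(CC=C(C)C)\C(=[N+]2CCCC2)[C@@H](CC=C(C)C)/C(O[Si](CC)(CC)CC)=C\[C@]1(C)C/C=C/C(C)(C)O[Si](CC)(CC)CC.[O-]S(=O)(=O)C(F)(F)F
F3 | step 12 | C3 benzyl carbonate, the benzyl analogue of 23 | CC(C)=CC[C@H]1/C=C(CC=C(C)C)\C(=O)[C@@](CC=C(C)C)(OC(=O)OCc2ccccc2)/C(O[Si](CC)(CC)CC)=C\[C@]1(C)C/C=C/C(C)(C)O[Si](CC)(CC)CC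
F4 | step 16 | tertiary allylic alcohol, desilylated 28 | CC(C)=CC[C@H]1C[C@@]2(CC=C(C)C)C(=O)O[C@@](CC=C(C)C)(C(=O)[C@@H](C(=O)C(C)C)[C@]1(C)C/C=C/C(C)(C)O)C2=O
F5 | step 16 | 1,3-diene with a (2E)-4-methylpenta-2,4-dienyl side chain on C6 | CC(C)=CC[C@H]1C[C@@]2(CC=C(C)C)C(=O)O[C@@](CC=C(C)C)(C(=O)[C@@H](C(=O)C(C)C)[C@]1(C)C/C=C/C(C)=C)C2=O
F6 | step 16 | triethylsilyl peroxide of the target | CC(C)=CC[C@H]1C[C@@]2(CC=C(C)C)C(=O)O[C@@](CC=C(C)C)(C(=O)[C@@H](C(=O)C(C)C)[C@]1(C)C/C=C/C(C)(C)OO[Si](CC)(CC)CC)C2=O
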